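## Retrosynthetic overview

1. Target 29 ⇐ global desilylation of acid 28. The C12 acid comes from late oxidation of the C7 isopropenyl methyl group (SeO2, then MnO2/NaClO2), and the C8 ester from coupling diol 23 with the Roche-ester-derived acid 3.
2. C8–OH ⇐ reduction of ketone 22 directed by the 6-OH. The C10 quaternary centre ⇐ vinyl cuprate addition to enone 19 (allylic oxidation of 18), anti to the C5 side chain.
3. C5 side chain and the cis C5/C6 pair ⇐ α-methylenation and reductive opening of cis-lactone 12. Lactone 12 ⇐ key Ireland–Claisen rearrangement of hydroxy acetate 8, which forms the C5–C4 bond with 1,3-chirality transfer from C9–O.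
4. 8 ⇐ (S)-carvone 4 by Luche reduction, acetylation, allylic oxidation at C6 and LiBH(s-Bu)3 reduction.
5. Rings: the cyclohexane is the carvone ring and is never opened. The only ring formed is the temporary γ-lactone (step 7), opened again in step 9.

Convention: ring carbons carry elemane numbers (C10 quaternary, C9 = CH2, C8, C7, C6, C5; C4/C3/C15 = the three-carbon unit on C5; C11/C12/C13 = the unit on C7; C1/C2 = vinyl; C14 = methyl on C10); β = the face of C14, α = the opposite face.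

## Route

Step 1
Reactants: 1 methyl (R)-3-hydroxy-2-methylpropanoate ((R)-Roche ester)
Product: 2 methyl (R)-3-(tert-butyldimethylsilyloxy)-2-methylpropanoate
Conditions: TBSCl, imidazole, CH2Cl2, 0 °C → rt
Reagents that add atoms: TBSCl (tert-butyldimethylsilyl chloride), CC(C)(C)[Si](C)(C)Cl
Why: O-silylation protects the primary alcohol and does not touch the stereocentre.

Step 2
Reactants: 2 methyl (R)-3-(tert-butyldimethylsilyloxy)-2-methylpropanoate
Product: 3 (R)-3-(tert-butyldimethylsilyloxy)-2-methylpropanoic acid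
Conditions: LiOH, THF/MeOH/H2O, 0 °C; then 1 M HCl to pH 4
Reagents that add atoms: LiOH (lithium hydroxide), [Li+].[OH-]
Why: Ester saponification at 0 °C is faster than enolisation or β-elimination, so the α-stereocentre is kept.

Step 3
Reactants: 4 (S)-(+)-carvone
Product: 5 (1S,5S)-cis-carveol
Conditions: NaBH4, CeCl3·7H2O, MeOH, −78 °C → 0 °C
Reagents that add atoms: none
Why: Luche 1,2-reduction delivers hydride axially and gives the cis (diequatorial) allylic alcohol, so C9–O is set β by the carvone stereocentre (C7).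

Step 4
Reactants: 5 (1S,5S)-cis-carveol
Product: 6 (1S,5S)-cis-carvyl acetate
Conditions: Ac2O, pyridine, DMAP (cat.), CH2Cl2, 0 °C → rt
Reagents that add atoms: acetic anhydride, CC(=O)OC(C)=O
Why: Acetylation protects the alcohol for the oxidation and installs the ester needed for the Claisen step.

Step 5
Reactants: 6 (1S,5S)-cis-carvyl acetate
Product: 7 (1S,5S)-2-methyl-4-oxo-5-(prop-1-en-2-yl)cyclohex-2-en-1-yl acetate
Conditions: CrO3, 3,5-dimethylpyrazole, CH2Cl2, −20 °C
Reagents that add atoms: CrO3 (chromium trioxide), O=[Cr](=O)=O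
Why: Allylic oxidation attacks the only ring allylic CH2 (C6, next to the =CH carbon) and gives the enone, as in valencene → nootkatone; no stereocentre is formed.

Step 6
Reactants: 7 (1S,5S)-2-methyl-4-oxo-5-(prop-1-en-2-yl)cyclohex-2-en-1-yl acetate
Product: 8 (1S,4S,5S)-4-hydroxy-2-methyl-5-(prop-1-en-2-yl)cyclohex-2-en-1-yl acetate (OAc; OH; isopropenyl all cis)
Conditions: LiBH(s-Bu)3, THF, −78 °C; H2O
Reagents that add atoms: none
Why: The bulky hydride attacks the β-methyl enone 1,2 from the equatorial direction and gives the axial 6β-alcohol cis to the adjacent isopropenyl group (the menthone → neomenthol pattern).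

Step 7
Reactants: 8 (1S,4S,5S)-4-hydroxy-2-methyl-5-(prop-1-en-2-yl)cyclohex-2-en-1-yl acetate
Product: 12 cis-fused lactone (3aS,7S,7aR)-4-methyl-7-(prop-1-en-2-yl)-3a,6,7,7a-tetrahydro-1-benzofuran-2(3H)-one (H-3a/H-7/H-7a all cis), via bis-TMS ketene acetal 9 (not isolated), via bis-TMS rearrangement product 10 (not isolated), via hydroxy acid 11 (not isolated)
Conditions: LiN(i-Pr)2 (2.5 equiv), TMSCl (3 equiv), THF, −78 °C → 60 °C; then 1 M HCl, THF, rt
Reagents that add atoms: none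
Why: Ireland–Claisen [3,3] rearrangement is suprafacial, so the new C5–C4 bond forms on the β-face that carried the C9–O bond; the cis 6β-OH then closes the γ-lactone.

Step 8
Reactants: 12 cis-fused lactone
Product: 15 α-methylene lactone (3-methylidene analogue of 12), via Mannich base 13 (not isolated), via ammonium iodide 14 (not isolated)
Conditions: LiN(i-Pr)2, THF, −78 °C; CH2=NMe2+ I−, −78 °C → rt; then MeI, MeOH; then NaHCO3 (aq), CH2Cl2
Reagents that add atoms: Eschenmoser's salt (N,N-dimethylmethyleneiminium iodide), C=[N+](C)C.[I-]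
Why: Lactone enolate Mannich reaction followed by quaternisation and Hofmann-type elimination installs the exocyclic methylene; the new α-centre becomes sp2.

Step 9
Reactants: 15 α-methylene lactone
Product: 16 diol 2-(3-hydroxyprop-1-en-2-yl)-3-methyl-6-(prop-1-en-2-yl)cyclohex-3-en-1-ol (C1/C2/C6 substituents all cis; = 6β-OH and 15-OH)
Conditions: i-Bu2AlH (4 equiv), CH2Cl2, −78 °C → 0 °C; Rochelle salt
Reagents that add atoms: none
Why: 1,2-reduction of the lactone gives the allylic primary alcohol (C15) and frees the 6β-OH without touching stereocentres.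

Step 10
Reactants: 16 diol
Product: 18 15-O-TBS 6-O-TES bis-silyl ether, via mono-TBS ether 17 (not isolated)
Conditions: TBSCl, imidazole, CH2Cl2, 0 °C; then TESOTf, 2,6-lutidine, −40 °C → 0 °C
Reagents that add atoms: TBSCl, CC(C)(C)[Si](C)(C)Cl; TESOTf (triethylsilyl triflate), CC[Si](CC)(CC)OS(=O)(=O)C(F)(F)F
Why: Silylation: the chloride selects the primary alcohol and the triflate then caps the hindered axial 6-OH with a group that can be removed separately.

Step 11
Reactants: 18 bis-silyl ether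
Product: 19 enone 4-[3-(tert-butyldimethylsilyloxy)prop-1-en-2-yl]-3-methyl-6-(prop-1-en-2-yl)-5-(triethylsilyloxy)cyclohex-2-en-1-one (C4/C5/C6 substituents all cis; C8 ketone)
Conditions: CrO3, 3,5-dimethylpyrazole, CH2Cl2, −20 °C
Reagents that add atoms: CrO3 (chromium trioxide), O=[Cr](=O)=O
Why: A second allylic oxidation converts the ring allylic CH2 (C8) of the trisubstituted alkene into the β-methyl enone; no stereocentre is formed.

Step 12
Reactants: 19 enone
Product: 22 β-hydroxy ketone (C8=O; 6β-OH; 7β-isopropenyl; 5β-[3-(TBSO)prop-1-en-2-yl]; 10β-methyl; 10α-vinyl), via TMS enol ether 20 (not isolated), via TES ketone 21 (not isolated)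
Conditions: CH2=CHMgBr, CuBr·SMe2 (10 mol %), TMSCl, THF, −78 °C → −40 °C; then AcOH/THF/H2O, rt
Reagents that add atoms: vinylmagnesium bromide, C=C[Mg]Br
Why: Copper-catalysed conjugate addition enters from the α-face, anti to the three β-substituents at C5, C6 and C7, so the C10 centre forms with vinyl trans to the C5 chain; mild acid then cleaves the TMS enol ether and the TES ether.

Step 13
Reactants: 22 β-hydroxy ketone
Product: 23 anti-1,3-diol (6β-OH; 8α-OH; 7β-isopropenyl; 5β-[3-(TBSO)prop-1-en-2-yl]; 10β-methyl; 10α-vinyl)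
Conditions: Me4NBH(OAc)3, MeCN/AcOH, −30 °C → 0 °C
Reagents that add atoms: none
Why: Evans–Saksena directed reduction: the axial 6β-OH binds boron and delivers hydride to the β-face of C8, giving the equatorial 8α-alcohol that external hydrides would not give because of the axial C14 and O6.

Step 14
Reactants: 23 anti-1,3-diol; 3 (R)-3-(tert-butyldimethylsilyloxy)-2-methylpropanoic acid
Product: 24 C8 ester (8α-O-[(R)-3-(TBSO)-2-methylpropanoyl]; 6β-OH free; 15-OTBS)
Conditions: DCC, DMAP (0.2 equiv), CH2Cl2, 0 °C → rt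
Reagents that add atoms: none
Why: Steglich esterification acylates the equatorial 8α-OH in preference to the axial 6β-OH, which is flanked by two branched carbons and 1,3-diaxial to C14.

Step 15
Reactants: 24 C8 ester
Product: 25 6-O-TES ether of 24
Conditions: TESOTf, 2,6-lutidine, CH2Cl2, −40 °C → 0 °C
Reagents that add atoms: TESOTf (triethylsilyl triflate), CC[Si](CC)(CC)OS(=O)(=O)C(F)(F)F
Why: Silylation masks the 6β-OH so that the C12 aldehyde of step 17 cannot close to a lactol and lactone.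

Step 16
Reactants: 25 6-O-TES ether
Product: 26 allylic alcohol (C7 unit = 3-hydroxyprop-1-en-2-yl; otherwise as 25)
Conditions: SeO2 (0.5 equiv), t-BuOOH (3 equiv), CH2Cl2, rt
Reagents that add atoms: tert-butyl hydroperoxide, CC(C)(C)OO; SeO2 (oxygen-transfer catalyst), O=[Se]=O
Why: Selenium dioxide allylic oxidation (ene reaction then [2,3]-shift) hydroxylates the methyl of the electron-richer isopropenyl group; the vinyl group has no allylic hydrogen and the C4 alkene is deactivated by its silyloxy group.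

Step 17
Reactants: 26 allylic alcohol
Product: 28 acrylic acid (C7 unit = C(=CH2)CO2H; 8α-ester; 6β-OTES; two OTBS), via enal 27 (not isolated)
Conditions: MnO2, CH2Cl2, rt; then NaClO2, NaH2PO4, 2-methyl-2-butene, t-BuOH/H2O, 0 °C
Reagents that add atoms: NaClO2 (sodium chlorite), [Na+].[O-]Cl=O
Why: MnO2 oxidises only the allylic primary alcohol, and Pinnick oxidation takes the enal to the acid without touching the alkenes, silyl ethers or ester.

Step 18
Reactants: 28 acrylic acid
Product: 29 target CNP0462645.4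
Conditions: HF·pyridine, pyridine, THF, 0 °C → rt; pH 5 buffer work-up
Reagents that add atoms: none
Why: Buffered fluoride desilylation removes the two TBS ethers and the TES ether; it leaves the ester and stereocentres alone and keeps the cis-γ-hydroxy acid from lactonising.

## Compound list

1 | methyl (R)-3-hydroxy-2-methylpropanoate ((R)-Roche ester) | COC(=O)[C@H](C)CO | starting material
2 | methyl (R)-3-(tert-butyldimethylsilyloxy)-2-methylpropanoate | COC(=O)[C@H](C)CO[Si](C)(C)C(C)(C)C | intermediate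
3 | (R)-3-(tert-butyldimethylsilyloxy)-2-methylpropanoic acid | OC(=O)[C@H](C)CO[Si](C)(C)C(C)(C)C | intermediate
4 | (S)-(+)-carvone | CC1=CC[C@@H](CC1=O)C(C)=C | starting material
5 | (1S,5S)-cis-carveol | O[C@H]1C[C@@H](C(C)=C)CC=C1C | intermediate
6 | (1S,5S)-cis-carvyl acetate | CC(=O)O[C@H]1C[C@@H](C(C)=C)CC=C1C | intermediate
7 | (1S,5S)-2-methyl-4-oxo-5-(prop-1-en-2-yl)cyclohex-2-en-1-yl acetate | CC(=O)O[C@H]1C[C@@H](C(C)=C)C(=O)C=C1C | intermediate
8 | (1S,4S,5S)-4-hydroxy-2-methyl-5-(prop-1-en-2-yl)cyclohex-2-en-1-yl acetate (all cis) | CC(=O)O[C@H]1C[C@@H](C(C)=C)[C@@H](O)C=C1C | intermediate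
9 | bis-TMS ketene acetal of 8 (6-OTMS; C9–O–C(OTMS)=CH2) | C=C(O[Si](C)(C)C)O[C@H]1C[C@@H](C(C)=C)[C@@H](O[Si](C)(C)C)C=C1C | intermediate
10 | bis-TMS rearrangement product (TMS ester of 11, 6-OTMS) | CC1=CC[C@@H](C(C)=C)[C@@H](O[Si](C)(C)C)[C@H]1CC(=O)O[Si](C)(C)C | intermediate
11 | hydroxy acid: 2-[6-hydroxy-2-methyl-5-(prop-1-en-2-yl)cyclohex-2-en-1-yl]acetic acid (C1/C5/C6 substituents all cis) | CC1=CC[C@@H](C(C)=C)[C@@H](O)[C@H]1CC(=O)O | intermediate
12 | cis-fused lactone (3aS,7S,7aR)-4-methyl-7-(prop-1-en-2-yl)-3a,6,7,7a-tetrahydro-1-benzofuran-2(3H)-one (H-3a/H-7/H-7a all cis) | CC1=CC[C@@H](C(C)=C)[C@H]2OC(=O)C[C@@H]12 | intermediate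
13 | Mannich base: 3-(dimethylaminomethyl) derivative of 12 (aminomethyl on the convex face, cis to H-3a) | CC1=CC[C@@H](C(C)=C)[C@H]2OC(=O)[C@H](CN(C)C)[C@@H]12 | intermediate
14 | trimethylammonium iodide of 13 | CC1=CC[C@@H](C(C)=C)[C@H]2OC(=O)[C@H](C[N+](C)(C)C)[C@@H]12.[I-] | intermediate
15 | α-methylene lactone: 3-methylidene analogue of 12 | CC1=CC[C@@H](C(C)=C)[C@H]2OC(=O)C(=C)[C@@H]12 | intermediate
16 | diol: 2-(3-hydroxyprop-1-en-2-yl)-3-methyl-6-(prop-1-en-2-yl)cyclohex-3-en-1-ol (C1/C2/C6 substituents all cis) | CC1=CC[C@@H](C(C)=C)[C@@H](O)[C@H]1C(=C)CO | intermediate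
17 | mono-TBS ether of 16 (15-OTBS, 6β-OH) | CC1=CC[C@@H](C(C)=C)[C@@H](O)[C@H]1C(=C)CO[Si](C)(C)C(C)(C)C | intermediate
18 | bis-silyl ether (15-OTBS, 6β-OTES) | CC1=CC[C@@H](C(C)=C)[C@@H](O[Si](CC)(CC)CC)[C@H]1C(=C)CO[Si](C)(C)C(C)(C)C | intermediate
19 | enone: 4-[3-(TBSO)prop-1-en-2-yl]-3-methyl-6-(prop-1-en-2-yl)-5-(triethylsilyloxy)cyclohex-2-en-1-one (C4/C5/C6 all cis) | CC1=CC(=O)[C@@H](C(C)=C)[C@@H](O[Si](CC)(CC)CC)[C@H]1C(=C)CO[Si](C)(C)C(C)(C)C | intermediate
20 | TMS enol ether (C8–OTMS, C8=C9; 10β-methyl, 10α-vinyl) | C=C[C@]1(C)C=C(O[Si](C)(C)C)[C@@H](C(C)=C)[C@@H](O[Si](CC)(CC)CC)[C@H]1C(=C)CO[Si](C)(C)C(C)(C)C | intermediate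
21 | TES ketone (C8=O, 6β-OTES, 15-OTBS) | C=C[C@]1(C)CC(=O)[C@@H](C(C)=C)[C@@H](O[Si](CC)(CC)CC)[C@H]1C(=C)CO[Si](C)(C)C(C)(C)C | intermediate
22 | β-hydroxy ketone (C8=O, 6β-OH, 7β-isopropenyl, 5β-[3-(TBSO)prop-1-en-2-yl], 10β-methyl, 10α-vinyl) | C=C[C@]1(C)CC(=O)[C@@H](C(C)=C)[C@@H](O)[C@H]1C(=C)CO[Si](C)(C)C(C)(C)C | intermediate
23 | anti-1,3-diol (6β-OH, 8α-OH, 15-OTBS) | C=C[C@]1(C)C[C@H](O)[C@@H](C(C)=C)[C@@H](O)[C@H]1C(=C)CO[Si](C)(C)C(C)(C)C | intermediate
24 | C8 ester: 8α-O-[(R)-3-(TBSO)-2-methylpropanoyl], 6β-OH, 15-OTBS | C=C[C@]1(C)C[C@H](OC(=O)[C@H](C)CO[Si](C)(C)C(C)(C)C)[C@@H](C(C)=C)[C@@H](O)[C@H]1C(=C)CO[Si](C)(C)C(C)(C)C | intermediate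
25 | 6-O-TES ether of 24 | C=C[C@]1(C)C[C@H](OC(=O)[C@H](C)CO[Si](C)(C)C(C)(C)C)[C@@H](C(C)=C)[C@@H](O[Si](CC)(CC)CC)[C@H]1C(=C)CO[Si](C)(C)C(C)(C)C | intermediate
26 | allylic alcohol (C12–OH on the C7 unit) | C=C[C@]1(C)C[C@H](OC(=O)[C@H](C)CO[Si](C)(C)C(C)(C)C)[C@@H](C(=C)CO)[C@@H](O[Si](CC)(CC)CC)[C@H]1C(=C)CO[Si](C)(C)C(C)(C)C | intermediate
27 | enal (C12 aldehyde) | C=C[C@]1(C)C[C@H](OC(=O)[C@H](C)CO[Si](C)(C)C(C)(C)C)[C@@H](C(=C)C=O)[C@@H](O[Si](CC)(CC)CC)[C@H]1C(=C)CO[Si](C)(C)C(C)(C)C | intermediate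
28 | acrylic acid (C12 acid, tris-silyl protected) | C=C[C@]1(C)C[C@H](OC(=O)[C@H](C)CO[Si](C)(C)C(C)(C)C)[C@@H](C(=C)C(=O)O)[C@@H](O[Si](CC)(CC)CC)[C@H]1C(=C)CO[Si](C)(C)C(C)(C)C | intermediate
29 | CNP0462645.4: 8α-O-[(R)-3-hydroxy-2-methylpropanoyl]-6β,15-dihydroxyelema-1,3,11(13)-trien-12-oic acid | C=C[C@]1(C)C[C@H](OC(=O)[C@H](C)CO)[C@@H](C(=C)C(=O)O)[C@@H](O)[C@H]1C(=C)CO | target

## Step count and risks

Total: 18 steps. Longest linear sequence: 16 steps (steps 3–18 from (S)-carvone); steps 1–2 make acid 3.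

Three steps most likely to fail:

Step 7 (Ireland–Claisen). The cis-1,3 isopropenyl group must go axial in the transition state, and acetate enolates can C-silylate. The fallback sets out from 8. K2CO3 in MeOH removes the acetate and gives cis-diol F1. Heating F1 with triethyl orthoacetate and catalytic propionic acid (xylene, 140 °C) runs a Johnson–Claisen rearrangement through the C9–O ketene acetal, the one that bonds to the unsubstituted alkene carbon. This gives hydroxy ethyl ester F2, which lactonises in the pot and comes back to the route at 12.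

Step 11 (second allylic oxidation). The doubly allylic C5–H and the C15 allylic ether position may compete with C8. The fallback sets out from 18 and avoids C–H oxidation. mCPBA (NaHCO3, CH2Cl2, −20 °C) epoxidises only the trisubstituted ring alkene, from the open α-face, to epoxide F3. PhSeSePh/NaBH4 in EtOH opens it at C9 to hydroxy selenide F4. H2O2 gives selenoxide F5, which undergoes syn-elimination away from the carbinol to tertiary allylic alcohol F6. (C5H5NH)[CrO3Cl] in CH2Cl2 then effects the oxidative 1,3-transposition (Babler–Dauben) and comes back at enone 19.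

Step 16 (SeO2 oxidation). The reagent must choose the isopropenyl group over the 2-(silyloxymethyl)vinyl group. The fallback sets out from 25. Ene-type chlorination with Ca(OCl)2 and CO2 (CH2Cl2/H2O, 0 °C) needs a free allylic methyl and gives allylic chloride F7. HCO2Na with catalytic Bu4NI in DMF gives allylic formate F8. NaHCO3 in MeOH cleaves only the formate and comes back at allylic alcohol 26.

Further compounds
F1 | step 7 | cis-diol (1S,4S,5S)-2-methyl-5-(prop-1-en-2-yl)cyclohex-2-ene-1,4-diol | O[C@H]1C[C@@H](C(C)=C)[C@@H](O)C=C1C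
F2 | step 7 | hydroxy ethyl ester (ethyl ester of hydroxy acid 11) | CC1=CC[C@@H](C(C)=C)[C@@H](O)[C@H]1CC(=O)OCC
F3 | step 11 | 9α,10α-epoxide of 18 | C[C@@]12O[C@@H]1C[C@@H](C(C)=C)[C@@H](O[Si](CC)(CC)CC)[C@H]2C(=C)CO[Si](C)(C)C(C)(C)C
F4 | step 11 | hydroxy selenide (10α-OH, 9β-SePh) | C[C@@]1(O)[C@@H]([Se]c2ccccc2)C[C@@H](C(C)=C)[C@@H](O[Si](CC)(CC)CC)[C@H]1C(=C)CO[Si](C)(C)C(C)(C)C
F5 | step 11 | selenoxide of F4 (mixture at selenium) | C[C@@]1(O)[C@@H]([Se](=O)c2ccccc2)C[C@@H](C(C)=C)[C@@H](O[Si](CC)(CC)CC)[C@H]1C(=C)CO[Si](C)(C)C(C)(C)C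
F6 | step 11 | tertiary allylic alcohol (10α-OH, C8=C9) | C[C@@]1(O)C=C[C@@H](C(C)=C)[C@@H](O[Si](CC)(CC)CC)[C@H]1C(=C)CO[Si](C)(C)C(C)(C)C
F7 | step 16 | allylic chloride (C12–Cl analogue of 26) | C=C[C@]1(C)C[C@H](OC(=O)[C@H](C)CO[Si](C)(C)C(C)(C)C)[C@@H](C(=C)CCl)[C@@H](O[Si](CC)(CC)CC)[C@H]1C(=C)CO[Si](C)(C)C(C)(C)C
F8 | step 16 | allylic formate (C12–OCHO analogue of 26) | C=C[C@]1(C)C[C@H](OC(=O)[C@H](C)CO[Si](C)(C)C(C)(C)C)[C@@H](C(=C)COC=O)[C@@H](O[Si](CC)(CC)CC)[C@H]1C(=C)CO[Si](C)(C)C(C)(C)C
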